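The target maps onto gibberellin A(7) plus one carbon, C20, on C10. The route disconnects C10–C20 (and, transiently, C1–C20): a C20 carbenoid carried by C19 adds across the C1=C10 alkene of ring A, closing a cyclopropane and the cyclopentanone C4–C19–C20–C10–C5 in one operation and fixing C10. The step exploits the axial C19 acyl group on C4, which sits 1,3 to C10 on the α face of ring A and can reach no other alkene. The precursor is the 1(10)-ene C19 diazoketone made from gibberellin A(7) (7-methyl ester, 3-silyl ether). Later the cyclopropane is opened at C1–C20, C19–C20 is cleaved oxidatively, and C16=C17 is hydrated.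

Key step: step 5

Remark (assumptions and conventions): gibberellin A(7), the 3β-hydroxy-1,16-diene 19,10-lactone 7-acid of the gibberellin A series, is taken as the commercial fermentation product, a single enantiomer. Gibberellin numbering is used; α is the face of ring A that carries C19 (the lactone face of 1), β the face that carries C18 and the 3-oxygen; "exo" at C16 is the face of ring D syn to the C14 bridge. The 3-hydroxyl is carried as a tert-butyldimethylsilyl (TBS) ether: it cannot ionise with palladium and has no acidic or reducible acyl group for steps 6 and 8.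

Step 1
Reactants: 1 gibberellin A(7); 2 trimethylsilyldiazomethane
Product: 3 gibberellin A(7) methyl ester
Conditions: 2, PhMe/MeOH (4:1), 0 °C → rt
Reagents that add atoms: trimethylsilyldiazomethane (2), C[Si](C)(C)C=[N+]=[N-]
Why: Diazoalkane O-methylation of the only carboxylic acid is neutral, so the base-sensitive allylic lactone and the 3β-alcohol should stay untouched, and no stereocentre is involved.

Step 2
Reactants: 3 gibberellin A(7) methyl ester
Product: 4 gibberellin A(7) methyl ester 3-O-TBS ether
Conditions: TBSOTf, 2,6-lutidine, CH2Cl2, −78 → 0 °C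
Reagents that add atoms: tert-butyldimethylsilyl triflate, CC(C)(C)[Si](C)(C)OS(=O)(=O)C(F)(F)F
Why: A silyl triflate with a hindered pyridine base should silylate the hindered axial allylic 3β-alcohol (silyl ether protection) without ionising the lactone, with C3 unchanged.

Step 3
Reactants: 4 gibberellin A(7) methyl ester 3-O-TBS ether
Product: 5 7-methyl hydrogen 3β-(TBS-oxy)-20-norgibberella-1(10),16-diene-7,19-dioate (the 1(10)-ene 19-acid)
Conditions: Pd(PPh3)4 (5 mol %), HCO2NH4, dioxane, 80 °C; aq. citric acid work-up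
Reagents that add atoms: none
Why: Zerovalent palladium ionises the strained tertiary allylic C10–O bond from the β face to a π-allyl complex over C10–C1–C2 with the C19 carboxylate as leaving group, and with triphenylphosphine as ligand the formate-derived hydride should go to the less hindered terminus C2 (palladium-catalysed allylic hydrogenolysis, Tsuji type), which leaves the trisubstituted C1=C10 alkene, frees only the C19 acid and creates no stereocentre.

Step 4
Reactants: 5 the 1(10)-ene 19-acid; 2 trimethylsilyldiazomethane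
Product: 7 methyl 3β-(TBS-oxy)-19-(diazomethyl)-19-oxo-20-norgibberella-1(10),16-dien-7-oate (4α-diazoacetyl 1(10)-ene), via acid chloride 6 (not isolated)
Conditions: 1-chloro-N,N,2-trimethylprop-1-en-1-amine, CH2Cl2, 0 °C → rt; then 2 (3 equiv), MeCN/THF, 0 °C → rt
Reagents that add atoms: trimethylsilyldiazomethane (2), C[Si](C)(C)C=[N+]=[N-]; the chlorine of 6 comes from 1-chloro-N,N,2-trimethylprop-1-en-1-amine, CC(C)=C(Cl)N(C)C
Why: The α-chloroenamine converts the hindered tertiary acid into its chloride without free HCl (which could add to C16=C17), and C-acylation of the diazoalkane with loss of the silyl group gives the diazoketone (Arndt–Eistert-type acylation); C4 is quaternary, so no ketene can form and no stereocentre is at risk.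

Step 5
Reactants: 7 the 4α-diazoacetyl 1(10)-ene
Product: 8 methyl 3β-(TBS-oxy)-19-oxo-1α,20:19,20-dicyclogibberell-16-en-7-oate (cyclopropyl ketone; C20 bonded to C19, C10 and C1 on the α face)
Conditions: Rh2(OAc)4 (1 mol %), CH2Cl2, rt, slow addition of 7 at high dilution
Reagents that add atoms: none
Why: Dirhodium tetraacetate expels dinitrogen from the diazoketone and the electrophilic rhodium carbenoid at C20 adds to C1=C10 in a concerted, asynchronous [2+1] cycloaddition; the closest known reaction type is the intramolecular cyclopropanation of alkenyl α-diazoketones. The cyclopentanone ring (C4, C19, C20, C10, C5) closes by C20–C10 bond formation, 5-exo with respect to the C19–C4–C5–C10 tether, and the cyclopropane (C1, C10, C20) closes in the same event by C20–C1 bond formation. C10 is controlled by the tether: the diazoacetyl group is axial on the α face of C4 and 1,3 to C10, so C20 can bond only to the α face of C10, the face the lactone oxygen held in 1. C1 and C20 follow from the suprafacial addition and from the geometry of the cage, which allows only the cis-fused α-cyclopropane. The step needs chemoselectivity for C1=C10 over C16=C17, over C–H insertion and over carbene dimerisation: the tethered carbenoid cannot reach the exocyclic alkene, the electron-rich trisubstituted alkene held at bonding distance should outrun insertion into the allylic C2–H bonds, and slow addition suppresses dimers. The 3β-silyloxy group is anti to C19 and cannot form an oxonium ylide.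

Step 6
Reactants: 8 the cyclopropyl ketone
Product: 9 methyl 3β-(TBS-oxy)-19-oxo-19,20-cyclogibberell-16-en-7-oate (cyclopentanone with C20H2 between C19 and C10α)
Conditions: SmI2 (2.5 equiv), THF/DMPU, t-BuOH, −78 → 0 °C; aq. NH4Cl
Reagents that add atoms: none
Why: Electron transfer gives the C19 ketyl, which should cleave the cyclopropane bond that overlaps with its π system, the exocyclic C20–C1 bond (C20–C10 lies in the plane of the cyclopentanone), and a second electron with protonation gives C1H2 and the enolate, hence the ketone (reductive opening of a cyclopropyl ketone); ester, silyl ether and alkene are inert and C10 keeps C20.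

Step 7
Reactants: 9 the 16-ene cyclopentanone
Product: 10 methyl (16R)-3β-(TBS-oxy)-16-hydroxy-19-oxo-19,20-cyclogibberellan-7-oate (16-hydroxyl exo, 17-methyl endo)
Conditions: Co(acac)2 (20 mol %), PhSiH3, O2 (1 atm), iPrOH/THF, rt
Reagents that add atoms: dioxygen, O=O
Why: Hydrogen atom transfer from a cobalt hydride to C17 gives the tertiary C16 radical, which dioxygen should trap on the exo face of ring D (syn to C14, away from the C11–C12 bridge) before the silane reduces the peroxide to the alcohol (Mukaiyama hydration, Markovnikov); a radical, unlike a C16 cation, does not undergo Wagner–Meerwein shifts, and the ketone is not reduced.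

Step 8
Reactants: 10 the 16-hydroxy ketone
Product: 11 C19 trimethylsilyl enol ether (C19=C20) and 16-O-trimethylsilyl ether of 10
Conditions: TMSOTf, Et3N, CH2Cl2, 0 °C → rt; used crude
Reagents that add atoms: trimethylsilyl triflate, C[Si](C)(C)OS(=O)(=O)C(F)(F)F
Why: Soft enolisation with silyl triflate and amine gives the only possible enol ether of the C19 ketone (C4 is quaternary, so enolisation goes towards C20) and silylates the tertiary alcohol, while the hindered ester is left alone and no stereocentre changes.

Step 9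
Reactants: 11 the bis-silylated enol ether
Product: 14 7-methyl hydrogen 3β-(TBS-oxy)-16-hydroxy-20-oxogibberellane-7,19-dioate (19-acid 20-aldehyde; may close to the 19,20-lactol), via methoxy hydroperoxide 12 (not isolated), via silylated aldehyde 13 (not isolated)
Conditions: O3, CH2Cl2/MeOH, −78 °C; Me2S, −78 °C → rt; aq. citric acid, MeOH, rt
Reagents that add atoms: ozone, [O-][O+]=O
Why: Ozone cleaves the electron-rich C19=C20 enol ether (ozonolysis, Criegee mechanism): C19 leaves as the silyl ester, the C20 carbonyl oxide is trapped by methanol and reduced by dimethyl sulfide to the aldehyde, and mild acid removes both trimethylsilyl groups; no other alkene is left, and C4 and C10 are quaternary.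

Step 10
Reactants: 14 the 19-acid 20-aldehyde
Product: 15 7-methyl ester of 3β-(TBS-oxy)-16-hydroxygibberellane-7,19,20-trioic acid (19,20-diacid)
Conditions: NaClO2, NaH2PO4, 2-methyl-2-butene, t-BuOH/H2O, rt
Reagents that add atoms: sodium chlorite, [Na+].[O-]Cl=O
Why: Chlorite should oxidise the hindered neopentyl aldehyde, free or in equilibrium with its lactol, to the acid without touching the alcohol or the silyl ether (Pinnick oxidation); C10 is quaternary and cannot epimerise.

Step 11
Reactants: 15 the 19,20-diacid 7-methyl ester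
Product: 16 3β-(TBS-oxy)-16-hydroxygibberellane-7,19,20-trioic acid
Conditions: KOH (2 M), MeOH/H2O, reflux; then HCl to pH 2
Reagents that add atoms: water (as hydroxide), O
Why: Hot aqueous hydroxide saponifies the C7 methyl ester by acyl–oxygen cleavage; the 3-oxygen is still silylated and C19 is a carboxylate, so retro-aldol epimerisation at C3 is excluded, and the 7-carboxyl is already trans to C4 across C5–C6.

Step 12
Reactants: 16 the triacid 3-O-TBS ether
Product: 17 (16R)-3β,16-dihydroxygibberellane-7,19,20-trioic acid (target, CNP0183110.3)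
Conditions: HF (48 % aq.), MeCN, rt
Reagents that add atoms: none
Why: Fluoride cleaves the Si–O bond of the hindered secondary silyl ether (desilylation) under weakly acidic conditions that should not ionise the tertiary C16 alcohol, and no stereocentre is affected.

Compound list
1 | gibberellin A(7) (3β-hydroxy-1,16-diene 19,10α-lactone 7-acid) | C[C@]1(C5=O)[C@H]2[C@H](C(=O)O)[C@@]34C[C@@H](CC[C@H]3[C@]2(O5)C=C[C@@H]1O)C(=C)C4 | starting material
2 | trimethylsilyldiazomethane | C[Si](C)(C)C=[N+]=[N-] | starting material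
3 | gibberellin A(7) methyl ester | C[C@]1(C5=O)[C@H]2[C@H](C(=O)OC)[C@@]34C[C@@H](CC[C@H]3[C@]2(O5)C=C[C@@H]1O)C(=C)C4 | intermediate
4 | gibberellin A(7) methyl ester 3-O-TBS ether | C[C@]1(C5=O)[C@H]2[C@H](C(=O)OC)[C@@]34C[C@@H](CC[C@H]3[C@]2(O5)C=C[C@@H]1O[Si](C)(C)C(C)(C)C)C(=C)C4 | intermediate
5 | 1(10)-ene 19-acid (7-methyl ester, 3β-OTBS, 16-ene) | C[C@]1(C(=O)O)[C@H]2[C@H](C(=O)OC)[C@@]34C[C@@H](CC[C@H]3C2=CC[C@@H]1O[Si](C)(C)C(C)(C)C)C(=C)C4 | intermediate
6 | 19-acyl chloride of 5 (not isolated) | C[C@]1(C(=O)Cl)[C@H]2[C@H](C(=O)OC)[C@@]34C[C@@H](CC[C@H]3C2=CC[C@@H]1O[Si](C)(C)C(C)(C)C)C(=C)C4 | intermediate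
7 | 1(10)-ene C19 diazoketone (4α-diazoacetyl, 7-methyl ester, 3β-OTBS) | C[C@]1(C(=O)C=[N+]=[N-])[C@H]2[C@H](C(=O)OC)[C@@]34C[C@@H](CC[C@H]3C2=CC[C@@H]1O[Si](C)(C)C(C)(C)C)C(=C)C4 | intermediate
8 | cyclopropyl ketone (C20 bonded to C19, C10α and C1α) | C[C@]1(C5=O)[C@H]2[C@H](C(=O)OC)[C@@]34C[C@@H](CC[C@H]3[C@@]26[C@@H]5[C@H]6C[C@@H]1O[Si](C)(C)C(C)(C)C)C(=C)C4 | intermediate
9 | 19-oxo-19,20-cyclo compound (cyclopentanone C4–C19–C20–C10–C5, 16-ene) | C[C@]1(C5=O)[C@H]2[C@H](C(=O)OC)[C@@]34C[C@@H](CC[C@H]3[C@]2(C5)CC[C@@H]1O[Si](C)(C)C(C)(C)C)C(=C)C4 | intermediate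
10 | (16R)-16-hydroxy cyclopentanone (hydroxyl exo) | C[C@]1(C5=O)[C@H]2[C@H](C(=O)OC)[C@@]34C[C@@H](CC[C@H]3[C@]2(C5)CC[C@@H]1O[Si](C)(C)C(C)(C)C)[C@](C)(O)C4 | intermediate
11 | C19 trimethylsilyl enol ether, 16-O-trimethylsilyl ether | C[C@]1(C(O[Si](C)(C)C)=C5)[C@H]2[C@H](C(=O)OC)[C@@]34C[C@@H](CC[C@H]3[C@]25CC[C@@H]1O[Si](C)(C)C(C)(C)C)[C@](C)(O[Si](C)(C)C)C4 | intermediate
12 | C20 methoxy hydroperoxide, C19 trimethylsilyl ester, 16-O-trimethylsilyl ether (not isolated; both C20 epimers, which converge) | C[C@]1(C(=O)O[Si](C)(C)C)[C@H]2[C@H](C(=O)OC)[C@@]34C[C@@H](CC[C@H]3[C@]2(C(OC)OO)CC[C@@H]1O[Si](C)(C)C(C)(C)C)[C@](C)(O[Si](C)(C)C)C4 | intermediate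
13 | 20-aldehyde, C19 trimethylsilyl ester, 16-O-trimethylsilyl ether (not isolated) | C[C@]1(C(=O)O[Si](C)(C)C)[C@H]2[C@H](C(=O)OC)[C@@]34C[C@@H](CC[C@H]3[C@]2(C=O)CC[C@@H]1O[Si](C)(C)C(C)(C)C)[C@](C)(O[Si](C)(C)C)C4 | intermediate
14 | 19-acid 20-aldehyde (7-methyl ester, 3β-OTBS, 16-OH) | C[C@]1(C(=O)O)[C@H]2[C@H](C(=O)OC)[C@@]34C[C@@H](CC[C@H]3[C@]2(C=O)CC[C@@H]1O[Si](C)(C)C(C)(C)C)[C@](C)(O)C4 | intermediate
15 | 19,20-diacid 7-methyl ester (3β-OTBS, 16-OH) | C[C@]1(C(=O)O)[C@H]2[C@H](C(=O)OC)[C@@]34C[C@@H](CC[C@H]3[C@]2(C(=O)O)CC[C@@H]1O[Si](C)(C)C(C)(C)C)[C@](C)(O)C4 | intermediate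
16 | 7,19,20-triacid 3-O-TBS ether | C[C@]1(C(=O)O)[C@H]2[C@H](C(=O)O)[C@@]34C[C@@H](CC[C@H]3[C@]2(C(=O)O)CC[C@@H]1O[Si](C)(C)C(C)(C)C)[C@](C)(O)C4 | intermediate
17 | (16R)-3β,16-dihydroxygibberellane-7,19,20-trioic acid | C[C@]1(C(=O)O)[C@H]2[C@H](C(=O)O)[C@@]34C[C@@H](CC[C@H]3[C@]2(C(=O)O)CC[C@@H]1O)[C@](C)(O)C4 | target

Total step count: 12. Longest linear sequence: 12 (the route is fully linear from 1).

Steps most likely to fail

1. Step 3. Hydride may be transferred to the hindered C10 terminus of the π-allyl complex (giving a 1-ene with a C10–H bond), or the complex may lose a β-hydrogen to give dienes. The fallback sets out from 3 and changes the mechanism to dissolving-metal cleavage: Li in liquid NH3/THF at −78 °C with short contact and NH4Cl quench. The allyl anion should be protonated at the less substituted C2, and the free 3-hydroxyl (as alkoxide) cannot be eliminated. This gives the 3β-hydroxy 1(10)-ene 19-acid F1. TBSOTf (2.5 equiv) and 2,6-lutidine then give the silyl ester silyl ether F2, whose silyl ester is cleaved with K2CO3 in aqueous methanol. The route is rejoined at 5.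

2. Step 5. The acceptor-only rhodium carbenoid may be diverted into C–H insertion at the allylic C2 position or into intermolecular dimerisation before it reaches C1=C10. The fallback sets out from 5 (through 6, made as in step 4) and uses a stabilised diazo compound with a removable ester. Acylation of lithiated ethyl diazoacetate (LiN(iPr)2, THF, −78 °C) gives the ethyl 2-diazo-3-oxo ester F3. Cu(acac)2 in toluene at 100 °C, where copper carbenoids of diazo keto esters favour cyclopropanation over insertion, gives the cyclopropyl keto ester F4. SmI2 (THF, MeOH, −78 °C) opens C1–C20 to the β-keto ester F5, and Krapcho dealkoxycarbonylation (LiCl, wet DMSO, 150 °C) removes the ester. The route is rejoined at 9.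

3. Step 7. Facial selectivity in the trapping of the planar C16 radical by dioxygen may be poor and give both C16 epimers. The fallback sets out from 9 and replaces the radical hydration by a closed-shell, sterically controlled sequence. Dimethyldioxirane (acetone, 0 °C) should epoxidise C16=C17 from the exo face to the 16,17-epoxide F6. LiI with AcOH in THF opens it at the primary C17 to the iodohydrin F7, and Bu3SnH with AIBN (PhH, 80 °C) removes the iodine, with the C16–O bond untouched throughout. The route is rejoined at 10.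

Further compounds
F1 | step 3 | 3β-hydroxy 1(10)-ene 19-acid 7-methyl ester | C[C@]1(C(=O)O)[C@H]2[C@H](C(=O)OC)[C@@]34C[C@@H](CC[C@H]3C2=CC[C@@H]1O)C(=C)C4
F2 | step 3 | 19-TBS ester 3-O-TBS ether of F1 | C[C@]1(C(=O)O[Si](C)(C)C(C)(C)C)[C@H]2[C@H](C(=O)OC)[C@@]34C[C@@H](CC[C@H]3C2=CC[C@@H]1O[Si](C)(C)C(C)(C)C)C(=C)C4
F3 | step 5 | ethyl 2-diazo-3-oxo ester on C4 (C19 ketone, C20 diazo carbon bearing CO2Et) | C[C@]1(C(=O)C(=[N+]=[N-])C(=O)OCC)[C@H]2[C@H](C(=O)OC)[C@@]34C[C@@H](CC[C@H]3C2=CC[C@@H]1O[Si](C)(C)C(C)(C)C)C(=C)C4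
F4 | step 5 | cyclopropyl keto ester (C20 bonded to C19, C10α, C1α and CO2Et) | C[C@]1(C5=O)[C@H]2[C@H](C(=O)OC)[C@@]34C[C@@H](CC[C@H]3[C@@]26[C@]5(C(=O)OCC)[C@H]6C[C@@H]1O[Si](C)(C)C(C)(C)C)C(=C)C4
F5 | step 5 | ring-opened β-keto ester (C20 bears CO2Et; enolisable, both C20 epimers) | C[C@]1(C5=O)[C@H]2[C@H](C(=O)OC)[C@@]34C[C@@H](CC[C@H]3[C@]2(C5C(=O)OCC)CC[C@@H]1O[Si](C)(C)C(C)(C)C)C(=C)C4
F6 | step 7 | exo 16,17-epoxide of 9 | C[C@]1(C5=O)[C@H]2[C@H](C(=O)OC)[C@@]34C[C@@H](CC[C@H]3[C@]2(C5)CC[C@@H]1O[Si](C)(C)C(C)(C)C)[C@]6(OC6)C4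
F7 | step 7 | 17-iodo 16-hydroxy compound (hydroxyl exo) | C[C@]1(C5=O)[C@H]2[C@H](C(=O)OC)[C@@]34C[C@@H](CC[C@H]3[C@]2(C5)CC[C@@H]1O[Si](C)(C)C(C)(C)C)[C@](CI)(O)C4
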